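Ring A is cut at C5–C6. The 5,7-dihydroxy ring fused to ring C at C4a–C8a, with O1 on C8a and the C4 carbonyl on C4a, is a folded polyketide: C5 can come from an ester and C6–C7–C8 from an acetonyl group, both held cis on the C=C bond of a preformed, enantiopure ring C. One operation, a double deprotonation, then closes ring A by Claisen condensation and aromatises it while C2 stays untouched. The precursor is (S)-dihydropyran-4-one 15 with a 5-methoxycarbonyl and a 6-(2-oxopropyl) group and silyl ethers on the ring B phenol and the side-chain alcohol.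

Key step: step 8

Remark: Ar = 4-[(tert-butyldimethylsilyl)oxy]-3-[(2E)-3,7-dimethyl-7-[(triethylsilyl)oxy]oct-2-en-1-yl]phenyl.
Assumption: dienolate 8, amide acetal 11 and acylimidazole 14 are bought; 8 is otherwise made from methyl acetoacetate by two silylations.
Design remark: ring C is closed under neutral conditions before the acetonyl carbonyl exists. This avoids an open-chain 1,3,5-triketo ester, which would close to a pyrone, and keeps acid away from the para-silyloxybenzylic C–O bond. The ring B phenol stays silylated through the base step so that no quinone-methide-type opening of ring C can start from a phenoxide.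

Step 1
Reactants: 1 geranyl acetate
Product: 2 (2E)-7-hydroxy-3,7-dimethyloct-2-en-1-yl acetate
Conditions: Co(acac)2 (20 mol %), PhSiH3, O2 (1 atm), THF, rt; then aq. Na2S2O3
Reagents that add atoms: dioxygen, O=O
Why: Mukaiyama hydration (hydrogen-atom transfer, Markovnikov) should pick the electron-rich remote alkene over the 2,3-alkene deactivated by the allylic acetate, giving the tertiary alcohol and leaving the E geometry alone.

Step 2
Reactants: 2 (2E)-7-hydroxy-3,7-dimethyloct-2-en-1-yl acetate
Product: 3 (2E)-3,7-dimethyl-7-[(triethylsilyl)oxy]oct-2-en-1-yl acetate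
Conditions: TESOTf, 2,6-lutidine, CH2Cl2, −78 → 0 °C
Reagents that add atoms: triethylsilyl trifluoromethanesulfonate, CC[Si](CC)(CC)OS(=O)(=O)C(F)(F)F
Why: O-Silylation with a silyl triflate and a hindered base is the standard way to cap a tertiary alcohol and does not touch the allylic acetate.

Step 3
Reactants: 4 4-hydroxy-3-iodobenzaldehyde
Product: 5 4-[(tert-butyldimethylsilyl)oxy]-3-iodobenzaldehyde
Conditions: TBSCl, imidazole, DMF, rt
Reagents that add atoms: tert-butyldimethylsilyl chloride, CC(C)(C)[Si](C)(C)Cl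
Why: Imidazole-mediated O-silylation of an acidic phenol is fast and leaves aldehyde and iodide untouched.

Step 4
Reactants: 5 4-[(tert-butyldimethylsilyl)oxy]-3-iodobenzaldehyde; 3 (2E)-3,7-dimethyl-7-[(triethylsilyl)oxy]oct-2-en-1-yl acetate
Product: 7 4-[(tert-butyldimethylsilyl)oxy]-3-[(2E)-3,7-dimethyl-7-[(triethylsilyl)oxy]oct-2-en-1-yl]benzaldehyde (ArCHO), via arylzinc iodide 6 (not isolated)
Conditions: Zn dust, LiCl, THF, 40 °C; then 3, Pd(PPh3)4 (5 mol %), THF, 25 → 50 °C
Reagents that add atoms: none
Why: LiCl-assisted zinc insertion into the aryl–iodine bond tolerates the aldehyde, and the Negishi allyl–aryl coupling through a π-allylpalladium intermediate should join the aryl group to the unsubstituted allyl terminus with retention of the E geometry.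

Step 5
Reactants: 7 ArCHO; 8 1-methoxy-1,3-bis(trimethylsilyloxy)buta-1,3-diene
Product: 10 methyl (5S)-5-Ar-5-hydroxy-3-oxopentanoate, via bis-silyl aldol adduct 9 (not isolated)
Conditions: Ti(OiPr)4 (10 mol %), (S)-BINOL (10 mol %), 4 Å MS, THF, −78 °C → rt; then PPTS, MeOH, 0 °C
Reagents that add atoms: none
Why: In this catalytic asymmetric vinylogous Mukaiyama aldol the (S)-BINOL–titanium Lewis acid should expose the Si face of the aldehyde to the terminal carbon of the dienolate, setting C5 (the later C2) as S by catalyst control, after which mild methanolysis removes the two trimethylsilyl groups.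

Step 6
Reactants: 10 methyl (5S)-5-Ar-5-hydroxy-3-oxopentanoate; 11 N,N-dimethylacetamide dimethyl acetal
Product: 13 methyl (2S)-2-Ar-6-methyl-4-oxo-3,4-dihydro-2H-pyran-5-carboxylate, via enaminone 12 (not isolated)
Conditions: 11 (1.2 equiv), toluene, rt
Reagents that add atoms: none
Why: Amide-acetal condensation at the active methylene gives a push–pull enaminone whose β-carbon is attacked by the δ-hydroxyl with loss of dimethylamine (oxa-Michael addition–elimination, Maitland–Japp-type dihydropyranone synthesis), closing ring C without touching the benzylic C–O bond or its configuration.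

Step 7
Reactants: 13 methyl (2S)-2-Ar-6-methyl-4-oxo-3,4-dihydro-2H-pyran-5-carboxylate; 14 1-acetylimidazole
Product: 15 methyl (2S)-2-Ar-4-oxo-6-(2-oxopropyl)-3,4-dihydro-2H-pyran-5-carboxylate
Conditions: LiN(SiMe3)2 (1.1 equiv), THF, −78 °C; then 14 (1.3 equiv), −78 → −30 °C; AcOH/pH 6 buffer, cold; used without storage
Reagents that add atoms: none
Why: In this lateral C-acylation of a vinylogous enolate (Claisen-type), the 6-methyl protons, acidified through C5=C6 by the C4 ketone and the ester, should be removed first and the extended enolate acylated at its exocyclic carbon, while the released imidazolide deprotonates the more acidic product so that one equivalent of base suffices.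

Step 8
Reactants: 15 methyl (2S)-2-Ar-4-oxo-6-(2-oxopropyl)-3,4-dihydro-2H-pyran-5-carboxylate
Product: 17 (2S)-2-Ar-5,7-dihydroxy-2,3-dihydro-4H-chromen-4-one, via triketone 16 (not isolated)
Conditions: 15 added to LiN(iPr)2 (3.2 equiv), THF, −78 °C, then −78 → −20 °C; AcOH, −78 °C
Reagents that add atoms: none
Why: Proposed new method: the first equivalent of LiN(iPr)2 should remove a proton of the C6–CH2 group (extended enolate) and the second a proton of the terminal methyl, whose carbanion adds to the ester carbonyl on pyranone C5; methoxide leaves and triketone 16 enolises twice to the aromatic 5,7-diol, so the flavanone C5–C6 bond and ring A arise together. The closest known reaction types are the terminal C-acylation of β-diketone dianions by esters and the biomimetic Claisen cyclisation of 3,5,7-triketo esters to acylphloroglucinols; what is new is that the chain is already tied into ring C through O1. Ring A closes in a 6-(enolexo)-exo-trig mode, the only one open, since ester and acetonyl group are held cis on the C5=C6 bond while the C4 carbonyl lies trans to the side chain. No stereocentre is formed, and C2, set in step 5, is kept because its C–O bond is not part of the reacting system. The step needs C- instead of O-acylation (the mono-enolate oxygen could lactonise onto the ester to a fused α-pyrone) and enolisation of the side chain instead of C3 (a C3 enolate could expel O1 and open ring C): inverse addition to excess amide base at −78 °C gives the carbon-nucleophilic dianion at once, and the charge already in the side chain makes C3–H less acidic and O1 a poor leaving group. Aromatisation renders the closure irreversible, and a cold acidic quench returns the neutral flavanone before base can open it to the chalcone.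

Step 9
Reactants: 17 (2S)-2-Ar-5,7-dihydroxy-2,3-dihydro-4H-chromen-4-one
Product: 18 (2S)-5,7-dihydroxy-2-{4-hydroxy-3-[(2E)-7-hydroxy-3,7-dimethyloct-2-en-1-yl]phenyl}-2,3-dihydro-4H-chromen-4-one
Conditions: HF·pyridine, pyridine, THF, 0 °C → rt
Reagents that add atoms: none
Why: Fluoride desilylation should remove the aryl and the tertiary silyl ether under buffered, slightly acidic conditions in which the flavanone does not open to the chalcone and the phenol does not add to the neighbouring alkene.

Compound list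
1 | geranyl acetate | CC(C)=CCC/C(C)=C/COC(C)=O | starting material
2 | (2E)-7-hydroxy-3,7-dimethyloct-2-en-1-yl acetate | CC(=O)OC/C=C(\C)CCCC(C)(C)O | intermediate
3 | (2E)-3,7-dimethyl-7-[(triethylsilyl)oxy]oct-2-en-1-yl acetate | CC(=O)OC/C=C(\C)CCCC(C)(C)O[Si](CC)(CC)CC | intermediate
4 | 4-hydroxy-3-iodobenzaldehyde | O=Cc1ccc(O)c(I)c1 | starting material
5 | 4-[(tert-butyldimethylsilyl)oxy]-3-iodobenzaldehyde | O=Cc1ccc(O[Si](C)(C)C(C)(C)C)c(I)c1 | intermediate
6 | {2-[(tert-butyldimethylsilyl)oxy]-5-formylphenyl}zinc iodide | O=Cc1ccc(O[Si](C)(C)C(C)(C)C)c([Zn]I)c1 | intermediate (not isolated)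
7 | 4-[(tert-butyldimethylsilyl)oxy]-3-[(2E)-3,7-dimethyl-7-[(triethylsilyl)oxy]oct-2-en-1-yl]benzaldehyde (ArCHO) | C/C(=C\Cc1cc(C=O)ccc1O[Si](C)(C)C(C)(C)C)CCCC(C)(C)O[Si](CC)(CC)CC | intermediate
8 | 1-methoxy-1,3-bis(trimethylsilyloxy)buta-1,3-diene (ketene acetal geometry as supplied) | C=C(O[Si](C)(C)C)C=C(OC)O[Si](C)(C)C | starting material
9 | methyl (2Z,5S)-5-Ar-3,5-bis[(trimethylsilyl)oxy]pent-2-enoate | C/C(=C\Cc1cc([C@@H](O[Si](C)(C)C)C/C(O[Si](C)(C)C)=C/C(=O)OC)ccc1O[Si](C)(C)C(C)(C)C)CCCC(C)(C)O[Si](CC)(CC)CC | intermediate (not isolated)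
10 | methyl (5S)-5-Ar-5-hydroxy-3-oxopentanoate | C/C(=C\Cc1cc([C@@H](O)CC(=O)CC(=O)OC)ccc1O[Si](C)(C)C(C)(C)C)CCCC(C)(C)O[Si](CC)(CC)CC | intermediate
11 | N,N-dimethylacetamide dimethyl acetal | CC(OC)(OC)N(C)C | starting material
12 | methyl (5S)-5-Ar-2-[1-(dimethylamino)ethylidene]-5-hydroxy-3-oxopentanoate (enaminone geometry not fixed) | C/C(=C\Cc1cc([C@@H](O)CC(=O)C(C(=O)OC)=C(C)N(C)C)ccc1O[Si](C)(C)C(C)(C)C)CCCC(C)(C)O[Si](CC)(CC)CC | intermediate (not isolated)
13 | methyl (2S)-2-Ar-6-methyl-4-oxo-3,4-dihydro-2H-pyran-5-carboxylate | C/C(=C\Cc1cc([C@@H]2CC(=O)C(C(=O)OC)=C(C)O2)ccc1O[Si](C)(C)C(C)(C)C)CCCC(C)(C)O[Si](CC)(CC)CC | intermediate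
14 | 1-acetylimidazole | CC(=O)n1ccnc1 | starting material
15 | methyl (2S)-2-Ar-4-oxo-6-(2-oxopropyl)-3,4-dihydro-2H-pyran-5-carboxylate | C/C(=C\Cc1cc([C@@H]2CC(=O)C(C(=O)OC)=C(CC(C)=O)O2)ccc1O[Si](C)(C)C(C)(C)C)CCCC(C)(C)O[Si](CC)(CC)CC | intermediate
16 | (2S)-2-Ar-2,3-dihydro-4H-chromene-4,5,7(6H,8H)-trione | C/C(=C\Cc1cc([C@@H]2CC(=O)C3=C(CC(=O)CC3=O)O2)ccc1O[Si](C)(C)C(C)(C)C)CCCC(C)(C)O[Si](CC)(CC)CC | intermediate (not isolated)
17 | (2S)-2-Ar-5,7-dihydroxy-2,3-dihydro-4H-chromen-4-one | C/C(=C\Cc1cc([C@@H]2CC(=O)c3c(O)cc(O)cc3O2)ccc1O[Si](C)(C)C(C)(C)C)CCCC(C)(C)O[Si](CC)(CC)CC | intermediate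
18 | (2S)-5,7-dihydroxy-2-{4-hydroxy-3-[(2E)-7-hydroxy-3,7-dimethyloct-2-en-1-yl]phenyl}-2,3-dihydro-4H-chromen-4-one | C/C(=C\Cc1cc([C@@H]2CC(=O)c3c(O)cc(O)cc3O2)ccc1O)CCCC(C)(C)O | target

Total steps: 9. Longest linear sequence: 8 steps (steps 1, 2, 4, 5, 6, 7, 8, 9, from geranyl acetate 1 to 18).

Steps most likely to fail

1. Step 8. Ring closure through oxygen instead of carbon (lactonisation of the mono-enolate onto the ester) may outrun the Claisen closure. Slow second deprotonation may also allow β-elimination at C3, opening ring C and eroding the C2 configuration. The fallback uses known chemistry, sets out from 3 and returns at 18: ring A is bought in as a chromone and C2 is set by a catalytic asymmetric conjugate arylation.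
 - 4-Bromo-2-iodophenol would be silylated (TBSCl, imidazole, DMF) to (4-bromo-2-iodophenoxy)(tert-butyl)dimethylsilane F1.
 - Zinc insertion into its C–I bond (Zn, LiCl, THF) and Pd(PPh3)4-catalysed coupling with 3 should give [4-bromo-2-[(2E)-3,7-dimethyl-7-[(triethylsilyl)oxy]oct-2-en-1-yl]phenoxy](tert-butyl)dimethylsilane F2.
 - Bromine–lithium exchange (n-BuLi, THF, −78 °C), B(OiPr)3 and aqueous NH4Cl would give the boronic acid ArB(OH)2 F3.
 - 5,7-Dihydroxychromone would be silylated (TBSOTf, 2,6-lutidine, CH2Cl2) to 5,7-bis[(tert-butyldimethylsilyl)oxy]-4H-chromen-4-one F4.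
 - Rhodium-catalysed asymmetric 1,4-addition of F3 to F4 ([RhOH(cod)]2, an electron-poor MeO-BIPHEP-type bisphosphine in the antipode that leads to the 2S series, toluene/H2O, rt) should give (2S)-2-Ar-5,7-bis[(tert-butyldimethylsilyl)oxy]-2,3-dihydro-4H-chromen-4-one F5.
 - HF·pyridine as in step 9 would then give 18.

2. Step 7. The stabilised extended enolate may be acylated sluggishly or on oxygen, or competing enolisation at C3 may open ring C. The fallback sets out from 13 and returns at 15. The lithium dienolate of 13 (LiN(SiMe3)2, THF, −78 °C) would be trapped with acetaldehyde in a vinylogous aldol addition and quenched cold with AcOH. This should give methyl (2S)-2-Ar-6-(2-hydroxypropyl)-4-oxo-3,4-dihydro-2H-pyran-5-carboxylate F6 as both carbinol epimers. F6 would be oxidised at once with Dess–Martin periodinane/NaHCO3 (CH2Cl2, 0 °C) to 15. The alcohol should not be stored, because it can lactonise onto the neighbouring ester.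

3. Step 4. Zinc insertion next to the bulky silyl ether may stall, the allyl group may be transferred to the aldehyde, or the alkene geometry may scramble through π-allyl isomerisation. The fallback sets out from 5 and returns at 7. Miyaura borylation of 5 (B2pin2, PdCl2(dppf), KOAc, dioxane, 80 °C) would give 4-[(tert-butyldimethylsilyl)oxy]-3-(4,4,5,5-tetramethyl-1,3,2-dioxaborolan-2-yl)benzaldehyde F7. A Suzuki–Miyaura allyl–aryl coupling of F7 with 3 (Pd(PPh3)4, K3PO4, THF/H2O, 50 °C) should then give 7.

Further compounds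
F1 | step 8 | (4-bromo-2-iodophenoxy)(tert-butyl)dimethylsilane | CC(C)(C)[Si](C)(C)Oc1ccc(Br)cc1I
F2 | step 8 | [4-bromo-2-[(2E)-3,7-dimethyl-7-[(triethylsilyl)oxy]oct-2-en-1-yl]phenoxy](tert-butyl)dimethylsilane | C/C(=C\Cc1cc(Br)ccc1O[Si](C)(C)C(C)(C)C)CCCC(C)(C)O[Si](CC)(CC)CC
F3 | step 8 | {4-[(tert-butyldimethylsilyl)oxy]-3-[(2E)-3,7-dimethyl-7-[(triethylsilyl)oxy]oct-2-en-1-yl]phenyl}boronic acid | C/C(=C\Cc1cc(B(O)O)ccc1O[Si](C)(C)C(C)(C)C)CCCC(C)(C)O[Si](CC)(CC)CC
F4 | step 8 | 5,7-bis[(tert-butyldimethylsilyl)oxy]-4H-chromen-4-one | O=c1ccoc2cc(O[Si](C)(C)C(C)(C)C)cc(O[Si](C)(C)C(C)(C)C)c12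
F5 | step 8 | (2S)-2-Ar-5,7-bis[(tert-butyldimethylsilyl)oxy]-2,3-dihydro-4H-chromen-4-one | C/C(=C\Cc1cc([C@@H]2CC(=O)c3c(O[Si](C)(C)C(C)(C)C)cc(O[Si](C)(C)C(C)(C)C)cc3O2)ccc1O[Si](C)(C)C(C)(C)C)CCCC(C)(C)O[Si](CC)(CC)CC
F6 | step 7 | methyl (2S)-2-Ar-6-(2-hydroxypropyl)-4-oxo-3,4-dihydro-2H-pyran-5-carboxylate (carbinol epimers) | C/C(=C\Cc1cc([C@@H]2CC(=O)C(C(=O)OC)=C(CC(C)O)O2)ccc1O[Si](C)(C)C(C)(C)C)CCCC(C)(C)O[Si](CC)(CC)CC
F7 | step 4 | 4-[(tert-butyldimethylsilyl)oxy]-3-(4,4,5,5-tetramethyl-1,3,2-dioxaborolan-2-yl)benzaldehyde | O=Cc1ccc(O[Si](C)(C)C(C)(C)C)c(B2OC(C)(C)C(C)(C)O2)c1
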